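**Strategy**

Everything rests on cutting the C2–C3 bond of ring C. In the isoflavone, O1 and C2 together are nothing but an O-methyl unit, the same as the 5-methoxy substituent; a ring A bearing two equivalent methoxy groups on either side of the C4 carbonyl therefore contains both. A rhodium carbene at C3 inserts into a methoxy C–H bond and, in one operation, forms C2–C3 and closes ring C as the isoflavanone, while the second methoxy group remains as 5-OMe. The precursor is a diazo ketone with 2,6-dimethoxy-4-silyloxyphenyl on the carbonyl and the silylated chromene of ring B on the diazo carbon; triisopropylsilyl ethers leave the methoxy groups as the only C–H bonds next to oxygen.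

Key step: step 9

Remark on the chemistry: the target has no stereocentre; the one stereocentre that the route creates (C3 of the isoflavanone) is formed racemic and is removed by the dehydrogenation that follows, so that compound is written without a stereodescriptor.

**Route**

Step 1
Reactants: 1 5-bromo-2-hydroxybenzaldehyde; 2 3-chloro-3-methylbut-1-yne
Product: 3 5-bromo-2-[(2-methylbut-3-yn-2-yl)oxy]benzaldehyde
Conditions: DBU, CuCl2 (cat.), MeCN, 0 °C to rt
Reagents that add atoms: none
Why: Copper-catalysed propargylic etherification (O-alkylation of the phenoxide by the copper-activated tertiary propargylic chloride) is the standard entry to aryl 1,1-dimethylpropargyl ethers and works best with acidic phenols such as 1.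

Step 2
Reactants: 3 5-bromo-2-[(2-methylbut-3-yn-2-yl)oxy]benzaldehyde
Product: 5 5-bromo-2-[(2-methylbut-3-yn-2-yl)oxy]phenol, via aryl formate 4 (not isolated)
Conditions: mCPBA, CH2Cl2, 0 °C to rt; then K2CO3, MeOH, rt
Reagents that add atoms: mCPBA, O=C(OO)c1cccc(Cl)c1 (one oxygen)
Why: Baeyer–Villiger (Dakin-type) oxidation of an ortho-alkoxybenzaldehyde proceeds by aryl migration to the formate, which mild methanolysis cleaves, and the alkyne and the aryl bromide are inert to the peracid.

Step 3
Reactants: 5 5-bromo-2-[(2-methylbut-3-yn-2-yl)oxy]phenol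
Product: 6 6-bromo-2,2-dimethyl-2H-chromen-8-ol
Conditions: PhNEt2, 170 °C
Reagents that add atoms: none
Why: The thermal aryl propargyl ether Claisen rearrangement goes to the only free ortho carbon and is followed by enolisation, 1,5-hydrogen shift and 6π electrocyclisation, the classical route to 2,2-dimethyl-2H-chromenes, which places bromine at C6 and the hydroxyl group at C8.

Step 4
Reactants: 6 6-bromo-2,2-dimethyl-2H-chromen-8-ol
Product: 7 [(6-bromo-2,2-dimethyl-2H-chromen-8-yl)oxy]tri(propan-2-yl)silane
Conditions: TIPSCl, imidazole, DMF, rt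
Reagents that add atoms: TIPSCl, CC(C)[Si](Cl)(C(C)C)C(C)C
Why: Standard silylation of a phenol gives an ether that tolerates the strong bases, the carbene and the quinone oxidant of the later steps and has no C–H bond next to oxygen.

Step 5
Reactants: 8 3,5-dimethoxyphenol
Product: 9 (3,5-dimethoxyphenoxy)tri(propan-2-yl)silane
Conditions: TIPSCl, imidazole, DMF, rt
Reagents that add atoms: TIPSCl, CC(C)[Si](Cl)(C(C)C)C(C)C
Why: Standard silylation of a phenol; the bulky, non-coordinating silyl ether is chosen because it does not direct metalation to its own neighbours in step 6.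

Step 6
Reactants: 9 (3,5-dimethoxyphenoxy)tri(propan-2-yl)silane
Product: 11 1-{2,6-dimethoxy-4-[tri(propan-2-yl)silyloxy]phenyl}ethan-1-one, via aryllithium 10 (not isolated)
Conditions: n-BuLi, THF, 0 °C to rt; MeC(O)N(OMe)Me, −78 to 0 °C; aq. NH4Cl
Reagents that add atoms: N-methoxy-N-methylacetamide, CC(=O)N(C)OC (acetyl group of 11); n-BuLi, [Li]CCCC (lithium of 10 only)
Why: Directed ortho-metalation takes place at the carbon between the two cooperating methoxy groups, the silyloxy group shielding its own neighbours, and the aryllithium is acylated by the Weinreb amide through a chelated adduct that releases the ketone only on work-up.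

Step 7
Reactants: 11 1-{2,6-dimethoxy-4-[tri(propan-2-yl)silyloxy]phenyl}ethan-1-one; 7 [(6-bromo-2,2-dimethyl-2H-chromen-8-yl)oxy]tri(propan-2-yl)silane
Product: 12 1-{2,6-dimethoxy-4-[tri(propan-2-yl)silyloxy]phenyl}-2-{2,2-dimethyl-8-[tri(propan-2-yl)silyloxy]-2H-chromen-6-yl}ethan-1-one
Conditions: Pd2(dba)3 (cat.), Xantphos, NaOtBu, THF, 65 °C
Reagents that add atoms: none
Why: Palladium-catalysed α-arylation of a ketone enolate is well established for aryl methyl ketones; 11 has a single enolisable position, the aryl bromide has two free ortho positions, and the wide-bite-angle ligand favours monoarylation.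

Step 8
Reactants: 12 1-{2,6-dimethoxy-4-[tri(propan-2-yl)silyloxy]phenyl}-2-{2,2-dimethyl-8-[tri(propan-2-yl)silyloxy]-2H-chromen-6-yl}ethan-1-one
Product: 13 2-diazo-1-{2,6-dimethoxy-4-[tri(propan-2-yl)silyloxy]phenyl}-2-{2,2-dimethyl-8-[tri(propan-2-yl)silyloxy]-2H-chromen-6-yl}ethan-1-one
Conditions: p-ABSA, DBU, MeCN, 0 °C to rt
Reagents that add atoms: 4-acetamidobenzenesulfonyl azide (p-ABSA), CC(=O)Nc1ccc(cc1)S(=O)(=O)N=[N+]=[N-]
Why: Regitz diazo transfer to a benzylic ketone methylene, acidified by both the carbonyl group and ring B, is the usual preparation of aryl diazo ketones from deoxybenzoins.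

Step 9
Reactants: 13 2-diazo-1-{2,6-dimethoxy-4-[tri(propan-2-yl)silyloxy]phenyl}-2-{2,2-dimethyl-8-[tri(propan-2-yl)silyloxy]-2H-chromen-6-yl}ethan-1-one
Product: 14 racemic 5-methoxy-3-{2,2-dimethyl-8-[tri(propan-2-yl)silyloxy]-2H-chromen-6-yl}-7-[tri(propan-2-yl)silyloxy]chroman-4-one
Conditions: Rh2(O2CCPh3)4 (2 mol%), CH2Cl2, 4 Å MS, 40 °C, 13 added over 6 h by syringe pump (final 0.005 M)
Reagents that add atoms: none
Why: Proposed new method: Rh2(O2CCPh3)4 (divalent rhodium) should expel N2 from 13 and give a rhodium carbene at C3, stabilised by ring B (with its para ring oxygen) as donor and by the aroyl group as acceptor, which takes up a C–H bond of an ortho-methoxy group through a three-centre, hydride-transfer-like transition state and so forms the C2–C3 bond. The closest known reaction types are intramolecular rhodium carbene C–H insertions beside an ether oxygen that turn ortho-alkoxyaryl diazo ketones into chromanones (and related diazo compounds into dihydrobenzofurans), and intermolecular insertions of donor-acceptor carbenes into the methyl group of methyl ethers; closure of a chromanone onto an aryl methyl ether has not been shown. Ring C closes as a six-membered ring by 1,6-insertion, in which the carbonyl carbon, two ring A carbons and the ether oxygen already link the carbene carbon to the methoxy carbon, the five-membered alternative being attack at oxygen. The stereocentre at C3 is not controlled because the catalyst is achiral, so 14 forms as a racemate, which is of no consequence since step 10 makes C3 trigonal. The selectivity needed is insertion over oxonium ylide formation and over bimolecular carbene reactions (dimerisation, cyclopropanation of the chromene alkene of a second molecule): the two ortho-methoxy groups twist the ketone out of the plane of ring A and place six equivalent, oxygen-activated C–H bonds beside the carbene, the ylide can only go on by an unfavourable 1,2-methyl shift and otherwise reverts, the bulky carboxylate ligands and the donor aryl group tame the carbene and disfavour attack at the flanked oxygen, the silyl ethers offer no other C–H bond next to oxygen, and slow addition at high dilution keeps the bimolecular paths down.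

Step 10
Reactants: 14 racemic 5-methoxy-3-{2,2-dimethyl-8-[tri(propan-2-yl)silyloxy]-2H-chromen-6-yl}-7-[tri(propan-2-yl)silyloxy]chroman-4-one
Product: 15 5-methoxy-3-{2,2-dimethyl-8-[tri(propan-2-yl)silyloxy]-2H-chromen-6-yl}-7-[tri(propan-2-yl)silyloxy]-4H-chromen-4-one
Conditions: DDQ, 1,4-dioxane, 100 °C
Reagents that add atoms: none
Why: Dehydrogenation of an isoflavanone by DDQ (hydride abstraction at C2 assisted by O1, then loss of the C3 proton) is a standard entry to isoflavones and removes the C3 stereocentre, while 2,2-dimethylchromenes and silyl ethers are stable to the quinone.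

Step 11
Reactants: 15 5-methoxy-3-{2,2-dimethyl-8-[tri(propan-2-yl)silyloxy]-2H-chromen-6-yl}-7-[tri(propan-2-yl)silyloxy]-4H-chromen-4-one
Product: 16 Glycyrrhizaisoflavone B, 7-hydroxy-3-(8-hydroxy-2,2-dimethyl-2H-chromen-6-yl)-5-methoxy-4H-chromen-4-one
Conditions: TBAF, AcOH, THF, 0 °C to rt
Reagents that add atoms: none
Why: Fluoride cleavage of aryl silyl ethers is fast and general, and buffering with acetic acid protects the base-sensitive pyranone ring and the chromene, while the 5-methyl ether is untouched.

**Compound list**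

1 | 5-bromo-2-hydroxybenzaldehyde | O=Cc1cc(Br)ccc1O | starting material
2 | 3-chloro-3-methylbut-1-yne | CC(C)(Cl)C#C | starting material
3 | 5-bromo-2-[(2-methylbut-3-yn-2-yl)oxy]benzaldehyde | O=Cc1cc(Br)ccc1OC(C)(C)C#C | intermediate
4 | 5-bromo-2-[(2-methylbut-3-yn-2-yl)oxy]phenyl formate | O=COc1cc(Br)ccc1OC(C)(C)C#C | intermediate (not isolated)
5 | 5-bromo-2-[(2-methylbut-3-yn-2-yl)oxy]phenol | Oc1cc(Br)ccc1OC(C)(C)C#C | intermediate
6 | 6-bromo-2,2-dimethyl-2H-chromen-8-ol | CC1(C)C=Cc2cc(Br)cc(O)c2O1 | intermediate
7 | [(6-bromo-2,2-dimethyl-2H-chromen-8-yl)oxy]tri(propan-2-yl)silane | CC(C)[Si](Oc1cc(Br)cc2C=CC(C)(C)Oc12)(C(C)C)C(C)C | intermediate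
8 | 3,5-dimethoxyphenol | COc1cc(O)cc(OC)c1 | starting material
9 | (3,5-dimethoxyphenoxy)tri(propan-2-yl)silane | COc1cc(OC)cc(O[Si](C(C)C)(C(C)C)C(C)C)c1 | intermediate
10 | {2,6-dimethoxy-4-[tri(propan-2-yl)silyloxy]phenyl}lithium | [Li]c1c(OC)cc(O[Si](C(C)C)(C(C)C)C(C)C)cc1OC | intermediate (not isolated)
11 | 1-{2,6-dimethoxy-4-[tri(propan-2-yl)silyloxy]phenyl}ethan-1-one | CC(=O)c1c(OC)cc(O[Si](C(C)C)(C(C)C)C(C)C)cc1OC | intermediate
12 | 1-{2,6-dimethoxy-4-[tri(propan-2-yl)silyloxy]phenyl}-2-{2,2-dimethyl-8-[tri(propan-2-yl)silyloxy]-2H-chromen-6-yl}ethan-1-one | COc1cc(O[Si](C(C)C)(C(C)C)C(C)C)cc(OC)c1C(=O)Cc1cc(O[Si](C(C)C)(C(C)C)C(C)C)c2OC(C)(C)C=Cc2c1 | intermediate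
13 | 2-diazo-1-{2,6-dimethoxy-4-[tri(propan-2-yl)silyloxy]phenyl}-2-{2,2-dimethyl-8-[tri(propan-2-yl)silyloxy]-2H-chromen-6-yl}ethan-1-one | COc1cc(O[Si](C(C)C)(C(C)C)C(C)C)cc(OC)c1C(=O)C(=[N+]=[N-])c1cc(O[Si](C(C)C)(C(C)C)C(C)C)c2OC(C)(C)C=Cc2c1 | intermediate (precursor of the key step)
14 | racemic 5-methoxy-3-{2,2-dimethyl-8-[tri(propan-2-yl)silyloxy]-2H-chromen-6-yl}-7-[tri(propan-2-yl)silyloxy]chroman-4-one | COc1cc(O[Si](C(C)C)(C(C)C)C(C)C)cc2OCC(c3cc(O[Si](C(C)C)(C(C)C)C(C)C)c4OC(C)(C)C=Cc4c3)C(=O)c12 | intermediate (product of the key step, racemate)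
15 | 5-methoxy-3-{2,2-dimethyl-8-[tri(propan-2-yl)silyloxy]-2H-chromen-6-yl}-7-[tri(propan-2-yl)silyloxy]-4H-chromen-4-one | COc1cc(O[Si](C(C)C)(C(C)C)C(C)C)cc2occ(-c3cc(O[Si](C(C)C)(C(C)C)C(C)C)c4OC(C)(C)C=Cc4c3)c(=O)c12 | intermediate
16 | Glycyrrhizaisoflavone B, 7-hydroxy-3-(8-hydroxy-2,2-dimethyl-2H-chromen-6-yl)-5-methoxy-4H-chromen-4-one | COc1cc(O)cc2occ(-c3cc(O)c4c(c3)C=CC(C)(C)O4)c(=O)c12 | target

**Step count and risks**

Total step count: 11. Longest linear sequence: 9 steps (steps 1–4, then 7–11); the ring A branch (steps 5–6) joins at step 7.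

Steps most likely to fail:

Step 9. The carbene may attack a methoxy oxygen instead of a C–H bond and go on from the ylide by methyl shift or demethylation, or it may be lost to dimerisation or to cyclopropanation of the chromene alkene of a second molecule. The fallback is the deoxybenzoin route to isoflavones, which is known chemistry; it sets out from 12 and rejoins the route at 15. BCl3 in CH2Cl2 at −78 °C should remove one of the two equivalent ortho-methyl groups through the boron chelate of the ketone and give 1-{2-hydroxy-6-methoxy-4-[tri(propan-2-yl)silyloxy]phenyl}-2-{2,2-dimethyl-8-[tri(propan-2-yl)silyloxy]-2H-chromen-6-yl}ethan-1-one F1. Heating this phenol with N,N-dimethylformamide dimethyl acetal in toluene at 90 °C should formylate the methylene group and close ring C with loss of dimethylamine and methanol, which gives 15 without passing through 13 and 14.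

Step 7. The hot alkoxide may cause double arylation of the methyl group or loss of a silyl group, and enolisation of the twisted, hindered ketone may be slow. The fallback forms the ketone by acylation of the aryllithium instead of arylation of an enolate; it sets out from 7 (with 10, made from 9 as in step 6) and rejoins the route at 12. Negishi-type coupling of 7 with the Reformatsky reagent BrZnCH2CO2Et (Pd(dba)2, XPhos, THF, 60 °C) should give ethyl 2-{2,2-dimethyl-8-[tri(propan-2-yl)silyloxy]-2H-chromen-6-yl}acetate F2. Treatment with MeNH(OMe)·HCl and i-PrMgCl in THF at −20 °C should convert the ester into N-methoxy-N-methyl-2-{2,2-dimethyl-8-[tri(propan-2-yl)silyloxy]-2H-chromen-6-yl}acetamide F3. Addition of 10 to F3 in THF at −78 °C and aqueous work-up should give 12.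

Step 8. Diazo transfer to the singly activated methylene may stall, or the electron-rich diazo ketone may decompose during isolation. The fallback makes the diazo group by fragmentation of a tosylhydrazone; it sets out from 12 and rejoins the route at 13. Riley oxidation (SeO2, aqueous 1,4-dioxane, 90 °C) should give 1-{2,6-dimethoxy-4-[tri(propan-2-yl)silyloxy]phenyl}-2-{2,2-dimethyl-8-[tri(propan-2-yl)silyloxy]-2H-chromen-6-yl}ethane-1,2-dione F4. TsNHNH2 in MeOH at 50 °C should condense only at the carbonyl next to ring B, the other being shielded by two ortho-methoxy groups, and give N'-(2-{2,6-dimethoxy-4-[tri(propan-2-yl)silyloxy]phenyl}-1-{2,2-dimethyl-8-[tri(propan-2-yl)silyloxy]-2H-chromen-6-yl}-2-oxoethylidene)-4-methylbenzenesulfonohydrazide F5 (C=N geometry not defined; either isomer should fragment). DBU in CH2Cl2 at rt should then expel sulfinate (Bamford–Stevens fragmentation of an α-keto tosylhydrazone) and give 13.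

**Further compounds**

F1 | step 9 | 1-{2-hydroxy-6-methoxy-4-[tri(propan-2-yl)silyloxy]phenyl}-2-{2,2-dimethyl-8-[tri(propan-2-yl)silyloxy]-2H-chromen-6-yl}ethan-1-one | COc1cc(O[Si](C(C)C)(C(C)C)C(C)C)cc(O)c1C(=O)Cc1cc(O[Si](C(C)C)(C(C)C)C(C)C)c2OC(C)(C)C=Cc2c1
F2 | step 7 | ethyl 2-{2,2-dimethyl-8-[tri(propan-2-yl)silyloxy]-2H-chromen-6-yl}acetate | CCOC(=O)Cc1cc(O[Si](C(C)C)(C(C)C)C(C)C)c2OC(C)(C)C=Cc2c1
F3 | step 7 | N-methoxy-N-methyl-2-{2,2-dimethyl-8-[tri(propan-2-yl)silyloxy]-2H-chromen-6-yl}acetamide | CON(C)C(=O)Cc1cc(O[Si](C(C)C)(C(C)C)C(C)C)c2OC(C)(C)C=Cc2c1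
F4 | step 8 | 1-{2,6-dimethoxy-4-[tri(propan-2-yl)silyloxy]phenyl}-2-{2,2-dimethyl-8-[tri(propan-2-yl)silyloxy]-2H-chromen-6-yl}ethane-1,2-dione | COc1cc(O[Si](C(C)C)(C(C)C)C(C)C)cc(OC)c1C(=O)C(=O)c1cc(O[Si](C(C)C)(C(C)C)C(C)C)c2OC(C)(C)C=Cc2c1
F5 | step 8 | N'-(2-{2,6-dimethoxy-4-[tri(propan-2-yl)silyloxy]phenyl}-1-{2,2-dimethyl-8-[tri(propan-2-yl)silyloxy]-2H-chromen-6-yl}-2-oxoethylidene)-4-methylbenzenesulfonohydrazide (C=N geometry not defined) | COc1cc(O[Si](C(C)C)(C(C)C)C(C)C)cc(OC)c1C(=O)C(=NNS(=O)(=O)c1ccc(C)cc1)c1cc(O[Si](C(C)C)(C(C)C)C(C)C)c2OC(C)(C)C=Cc2c1
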